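A direct plan would build the flat flavone A1 by carbonylative annulation of an iodophenol with an arylacetylene, reduce it with a CuH/bisphosphine catalyst to flavanone A2, hydroxylate C3 by Rubottom oxidation to A3, debenzylate to aromadendrin A4 and alkylate O7 last with chloro alcohol A5.
- Conjugate reduction of A1 to A2: ring C would be made flat and then taken down again. Hydride addition to a 2-aryl-5-alkoxychromone is slow, and A2 must be enolised again for the C3 oxidation, which invites ring opening and loss of C2.
- Hydrogenolysis of the three benzyl ethers of A3: the O1–C2 bond is itself a benzylic ether and the ketone is reducible. The benzyl groups also keep the side-chain alkene out until the end.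
- Final O-alkylation of unprotected A4 with A5 under base: four hydroxyls compete, and the base-labile trans-dihydroflavonol can open, epimerise or oxidise, on the most valuable intermediate.

**Retrosynthetic overview**
- Key disconnection: C2–C1′ (ring B to ring C) together with C3–O. In ring C, C2 is the β-carbon and C3 the α-carbon of the C4 ketone, and the trans aryl/hydroxyl pair on them is the retron of an aryl–oxygen addition across the C2=C3 bond of a chromone.
- Ring B would therefore be joined last, as an arylzinc reagent added to C2 under [RhCl((S)-binap)]2. The enol silane formed by silyl trapping would be oxidised at C3 in the same operation, so both stereocentres arise together from a flat, achiral precursor.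
- Ring order: rings A and C enter together as achiral 5,7-dihydroxychromone, no ring is closed, and ring B comes last. The hydrogen bond from 5-OH of ring A to the C4 carbonyl leaves 7-OH as the only reactive phenol, so the side chain goes on first.
- By design there is no flavone to reduce, no isolated flavanone to re-enolise, no benzyl ether or hydrogenolysis, and no alkylation of a polyphenolic dihydroflavonol. Three silyl ethers leave in one mildly acidic fluoride step.

Key step: step 4

Remark: 5,7-dihydroxychromone and (4-bromophenoxy)(tert-butyl)dimethylsilane are taken as catalogue compounds, and (S)-BINAP is assumed, by analogy with the sense known for cyclic enones, to steer the aryl group to the face of C2 that gives the 2S enol silane; if the sense were opposite, (R)-BINAP would be used.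

Step 1
Reactants: 1 2-methyl-2-vinyloxirane (isoprene monoxide, racemic)
Product: 2 (2E)-4-chloro-2-methylbut-2-en-1-ol
Conditions: TiCl4 (1.1 equiv), CH2Cl2, −85 °C; then 1 M HCl
Reagents that add atoms: titanium tetrachloride, Cl[Ti](Cl)(Cl)Cl
Why: Lewis acid-mediated SN2′ opening of a vinyl epoxide, in which chloride is delivered from titanium to the vinyl terminus as the tertiary C–O bond breaks, which at low temperature should give mainly the E-alkene (CH2OH trans to CH2Cl), a minor Z isomer being removed by chromatography.

Step 2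
Reactants: 3 5,7-dihydroxy-4H-chromen-4-one (5,7-dihydroxychromone); 2 (2E)-4-chloro-2-methylbut-2-en-1-ol
Product: 4 5-hydroxy-7-{[(2E)-4-hydroxy-3-methylbut-2-en-1-yl]oxy}-4H-chromen-4-one
Conditions: K2CO3 (1.2 equiv), NaI (10 mol%), acetone, 50 °C
Reagents that add atoms: none
Why: Williamson ether synthesis (SN2 at the primary allylic carbon, assisted by iodide), in which the 5-hydroxyl is held in a hydrogen bond to the C4 carbonyl so that carbonate deprotonates and alkylates the vinylogous-acid 7-hydroxyl alone, on an achiral chromone that has no centre to epimerise.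

Step 3
Reactants: 4 5-hydroxy-7-{[(2E)-4-hydroxy-3-methylbut-2-en-1-yl]oxy}-4H-chromen-4-one
Product: 5 5-[(tert-butyldimethylsilyl)oxy]-7-{[(2E)-4-[(tert-butyldimethylsilyl)oxy]-3-methylbut-2-en-1-yl]oxy}-4H-chromen-4-one
Conditions: TBSOTf (2.5 equiv), 2,6-lutidine (4 equiv), CH2Cl2, 0 °C to rt
Reagents that add atoms: tert-butyldimethylsilyl trifluoromethanesulfonate, CC(C)(C)[Si](C)(C)OS(=O)(=O)C(F)(F)F
Why: Silyl ether formation with a silyl triflate, reactive enough to cap the hydrogen-bonded 5-hydroxyl as well as the primary alcohol, so that no acidic proton meets the organozinc reagent and all protecting groups are of one kind.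

Step 4
Reactants: 5 5-[(tert-butyldimethylsilyl)oxy]-7-{[(2E)-4-[(tert-butyldimethylsilyl)oxy]-3-methylbut-2-en-1-yl]oxy}-4H-chromen-4-one; 6 (4-bromophenoxy)(tert-butyl)dimethylsilane
Product: 11 (2R,3R)-5-[(tert-butyldimethylsilyl)oxy]-2-{4-[(tert-butyldimethylsilyl)oxy]phenyl}-7-{[(2E)-4-[(tert-butyldimethylsilyl)oxy]-3-methylbut-2-en-1-yl]oxy}-3-hydroxy-2,3-dihydro-4H-chromen-4-one, via aryllithium 7 (not isolated), via arylzinc chloride 8 (not isolated), via trimethylsilyl enol ether 9 (not isolated), via silyloxy epoxide 10 (not isolated)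
Conditions: 6 (2.5 equiv), n-BuLi, THF, −78 °C, then ZnCl2, 0 °C; 5, TMSCl (2 equiv), [RhCl((S)-binap)]2 (2.5 mol%), THF, 20 °C; cold NaHCO3 wash; DMDO (1.1 equiv), acetone–CH2Cl2, −78 °C; citric acid, THF–H2O, 0 °C
Reagents that add atoms: dimethyldioxirane, CC1(C)OO1
Why: Bromine–lithium exchange and transmetalation give arylzinc chloride 8, whose aryl group passes to rhodium to form an aryl complex of monovalent rhodium that inserts the chromone C2=C3 bond (aryl to C2); TMSCl silylates the resulting metal enolate on oxygen to enol silane 9 and returns Rh–Cl to the cycle, after which dimethyldioxirane epoxidises the C3=C4 enol ether and mild acid opens silyloxy epoxide 10 to the 3-hydroxy ketone (Rubottom oxidation). The closest known reaction type is the [RhCl(binap)]2-catalysed asymmetric 1,4-addition of arylzinc chlorides with TMSCl to 4-quinolones and 2,3-dihydro-4-pyridones, the nitrogen analogues of chromones, which themselves are known acceptors for rhodium-catalysed arylboron additions. No ring is closed: the step forms C2–C1′ and C3–O on the existing ring C and joins ring B to the molecule. C2 is set by the catalyst, (S)-BINAP steering the aryl group to the face that gives the 2S enol silane, and C3 is set by relay, the dioxirane approaching anti to the C2 aryl group so that H2 and H3 become trans (2R,3R). The step needs 1,4- rather than 1,2-addition, secured because arylzinc chlorides do not add to ketones without the catalyst and because silyl trapping removes the enolate before it can expel the O1 aryloxide and open ring C. It also needs oxidation of the enol silane in preference to the side-chain alkene, secured by the far higher nucleophilicity of a silyl enol ether compared with a trisubstituted alkene that carries two allylic oxygens, at −78 °C with one equivalent of oxidant.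

Step 5
Reactants: 11 (2R,3R)-5-[(tert-butyldimethylsilyl)oxy]-2-{4-[(tert-butyldimethylsilyl)oxy]phenyl}-7-{[(2E)-4-[(tert-butyldimethylsilyl)oxy]-3-methylbut-2-en-1-yl]oxy}-3-hydroxy-2,3-dihydro-4H-chromen-4-one
Product: 12 (2R,3R)-3,5-dihydroxy-7-{[(2E)-4-hydroxy-3-methylbut-2-en-1-yl]oxy}-2-(4-hydroxyphenyl)-2,3-dihydro-4H-chromen-4-one
Conditions: HF·pyridine, THF–pyridine, 0 °C to rt
Reagents that add atoms: none
Why: Fluoride-induced cleavage of the two aryl silyl ethers and the primary silyl ether under mildly acidic conditions, in which the trans-dihydroflavonol cannot open at O1–C2 or epimerise and the allylic aryl ether and the E-alkene are left alone.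

**Compound list**

1 | 2-methyl-2-vinyloxirane (isoprene monoxide, racemic) | CC1(C=C)CO1 | starting material
2 | (2E)-4-chloro-2-methylbut-2-en-1-ol | C/C(=C\CCl)CO | intermediate
3 | 5,7-dihydroxy-4H-chromen-4-one | O=c1ccoc2cc(O)cc(O)c12 | starting material
4 | 5-hydroxy-7-{[(2E)-4-hydroxy-3-methylbut-2-en-1-yl]oxy}-4H-chromen-4-one | C/C(=C\COc1cc(O)c2c(c1)occc2=O)CO | intermediate
5 | 5-[(tert-butyldimethylsilyl)oxy]-7-{[(2E)-4-[(tert-butyldimethylsilyl)oxy]-3-methylbut-2-en-1-yl]oxy}-4H-chromen-4-one | C/C(=C\COc1cc(O[Si](C)(C)C(C)(C)C)c2c(c1)occc2=O)CO[Si](C)(C)C(C)(C)C | intermediate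
6 | (4-bromophenoxy)(tert-butyl)dimethylsilane | CC(C)(C)[Si](C)(C)Oc1ccc(Br)cc1 | starting material
7 | {4-[(tert-butyldimethylsilyl)oxy]phenyl}lithium | [Li]c1ccc(O[Si](C)(C)C(C)(C)C)cc1 | intermediate
8 | {4-[(tert-butyldimethylsilyl)oxy]phenyl}zinc chloride | Cl[Zn]c1ccc(O[Si](C)(C)C(C)(C)C)cc1 | intermediate
9 | (2S)-5-[(tert-butyldimethylsilyl)oxy]-2-{4-[(tert-butyldimethylsilyl)oxy]phenyl}-7-{[(2E)-4-[(tert-butyldimethylsilyl)oxy]-3-methylbut-2-en-1-yl]oxy}-4-[(trimethylsilyl)oxy]-2H-chromene | C/C(=C\COc1cc(O[Si](C)(C)C(C)(C)C)c2c(c1)O[C@H](c1ccc(O[Si](C)(C)C(C)(C)C)cc1)C=C2O[Si](C)(C)C)CO[Si](C)(C)C(C)(C)C | intermediate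
10 | (2R,3R,4R)-5-[(tert-butyldimethylsilyl)oxy]-2-{4-[(tert-butyldimethylsilyl)oxy]phenyl}-7-{[(2E)-4-[(tert-butyldimethylsilyl)oxy]-3-methylbut-2-en-1-yl]oxy}-3,4-epoxy-4-[(trimethylsilyl)oxy]chromane, oxirane oxygen anti to the C2 aryl group | C/C(=C\COc1cc(O[Si](C)(C)C(C)(C)C)c2c(c1)O[C@H](c1ccc(O[Si](C)(C)C(C)(C)C)cc1)[C@H]3O[C@@]23O[Si](C)(C)C)CO[Si](C)(C)C(C)(C)C | intermediate
11 | (2R,3R)-5-[(tert-butyldimethylsilyl)oxy]-2-{4-[(tert-butyldimethylsilyl)oxy]phenyl}-7-{[(2E)-4-[(tert-butyldimethylsilyl)oxy]-3-methylbut-2-en-1-yl]oxy}-3-hydroxy-2,3-dihydro-4H-chromen-4-one | C/C(=C\COc1cc(O[Si](C)(C)C(C)(C)C)c2c(c1)O[C@H](c1ccc(O[Si](C)(C)C(C)(C)C)cc1)[C@@H](O)C2=O)CO[Si](C)(C)C(C)(C)C | intermediate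
12 | (2R,3R)-3,5-dihydroxy-7-{[(2E)-4-hydroxy-3-methylbut-2-en-1-yl]oxy}-2-(4-hydroxyphenyl)-2,3-dihydro-4H-chromen-4-one | C/C(=C\COc1cc(O)c2c(c1)O[C@H](c1ccc(O)cc1)[C@@H](O)C2=O)CO | target

Total steps: 5. Longest linear sequence: 5 steps (1 → 2 → 4 → 5 → 11 → 12).

**Steps most likely to fail**

Step 4: the aryl–rhodium species may add slowly or with poor facial selectivity to the electron-rich, peri-substituted chromone, or the enol silane may be lost before it is oxidised. The fallback sets out from 5. A conjugate addition of commercial {4-[(tert-butyldimethylsilyl)oxy]phenyl}boronic acid in toluene–water with [RhOH(cod)]2 and an electron-poor atropisomeric bisphosphine (MeO-F12-BIPHEP, the antipode that gives 2S) is a reaction type established for chromones. It would end in protonation and give the isolated flavanone (2S)-5-[(tert-butyldimethylsilyl)oxy]-2-{4-[(tert-butyldimethylsilyl)oxy]phenyl}-7-{[(2E)-4-[(tert-butyldimethylsilyl)oxy]-3-methylbut-2-en-1-yl]oxy}-2,3-dihydro-4H-chromen-4-one F1. Soft enolisation of this ketone (TMSOTf, Et3N, CH2Cl2, 0 °C) would then rejoin the route at enol silane 9, which is oxidised as in step 4.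

Step 1: the epoxide opening may give an E/Z mixture or the 1,2-chlorohydrin, and the allylic chloride may not keep. The fallback sets out from 3. O-Alkylation with prenyl bromide (K2CO3, acetone) would give 5-hydroxy-7-[(3-methylbut-2-en-1-yl)oxy]-4H-chromen-4-one F2. Allylic oxidation with SeO2 (catalytic) and t-BuOOH in CH2Cl2, which attacks the methyl group trans to the chain of a prenyl ether, would then lead to 4, where the route is rejoined.

Step 2: the bifunctional allylic chloride may ionise and give branched ethers, or alkylate ring carbons of the electron-rich chromone. The fallback sets out from 1 and 3. A Tsuji–Trost etherification with Pd(PPh3)4 (zerovalent palladium) in THF would add the 7-hydroxyl to the unsubstituted terminus of the π-allyl complex formed from the vinyl epoxide and should give 4 directly, where the route is rejoined. This fallback makes no new compound (F0).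

**Further compounds**

F1 | step 4 | (2S)-5-[(tert-butyldimethylsilyl)oxy]-2-{4-[(tert-butyldimethylsilyl)oxy]phenyl}-7-{[(2E)-4-[(tert-butyldimethylsilyl)oxy]-3-methylbut-2-en-1-yl]oxy}-2,3-dihydro-4H-chromen-4-one | C/C(=C\COc1cc(O[Si](C)(C)C(C)(C)C)c2c(c1)O[C@H](c1ccc(O[Si](C)(C)C(C)(C)C)cc1)CC2=O)CO[Si](C)(C)C(C)(C)C
F2 | step 1 | 5-hydroxy-7-[(3-methylbut-2-en-1-yl)oxy]-4H-chromen-4-one | CC(C)=CCOc1cc(O)c2c(c1)occc2=O
F0 | step 2 | none | none
A1 | direct plan | 5,7-bis(benzyloxy)-2-[4-(benzyloxy)phenyl]-4H-chromen-4-one | O=c1cc(-c2ccc(OCc3ccccc3)cc2)oc2cc(OCc3ccccc3)cc(OCc3ccccc3)c12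
A2 | direct plan | (2S)-5,7-bis(benzyloxy)-2-[4-(benzyloxy)phenyl]-2,3-dihydro-4H-chromen-4-one | C(Oc1cc(OCc2ccccc2)c2c(c1)O[C@H](c1ccc(OCc3ccccc3)cc1)CC2=O)c1ccccc1
A3 | direct plan | (2R,3R)-5,7-bis(benzyloxy)-2-[4-(benzyloxy)phenyl]-3-hydroxy-2,3-dihydro-4H-chromen-4-one | C(Oc1cc(OCc2ccccc2)c2c(c1)O[C@H](c1ccc(OCc3ccccc3)cc1)[C@@H](O)C2=O)c1ccccc1
A4 | direct plan | (2R,3R)-3,5,7-trihydroxy-2-(4-hydroxyphenyl)-2,3-dihydro-4H-chromen-4-one (aromadendrin) | Oc1cc(O)c2c(c1)O[C@H](c1ccc(O)cc1)[C@@H](O)C2=O
A5 | direct plan | (2E)-4-chloro-2-methylbut-2-en-1-ol | C/C(=C\CCl)CO
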